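**Retrosynthetic overview**
1. The strategy rests on ring C (O1, C2, C3, C4, C4a, C8a): cutting O1–C2 and C3–C4 separates an A-ring salicylaldehyde unit that already carries C4 from a B-ring styrene that supplies C2 and C3. C2 is the only stereocentre.
2. Ring C is the only ring formed (step 5), by a chiral-acid [4+2] of the A-ring dimethyl acetal with the styrene, which gives a 4-methoxyflavan. Rings A and B are bought as the two aldehydes.
3. The C4 ketone comes from DDQ oxidation of the C4 methyl ether, which erases C4 and keeps C2.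
4. Ring A is then decorated: 7-O-(1,1-dimethylallyl) ether, iodination at C6 (blocking group and coupling handle), Claisen shift O7→C8, Suzuki alkenylation at C6, desilylation.

Key step: step 5

Remark 1: the sense of induction of the chiral acid in step 5 cannot be predicted with confidence; the catalyst enantiomer that gives the (2S,4S) series is chosen by trial.
Remark 2: the B-ring phenols are carried as TIPS ethers (not TBS) so that they survive DBU and aqueous phosphate; a free 2'- or 4'-phenoxide would open ring C through a quinone methide and racemise C2.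
Remark 3: 3-chloro-3-methylbut-1-yne is taken as a commercial compound.

**Route**

Step 1
Reactants: 1 2,4,6-trihydroxybenzaldehyde
Product: 2 2,4-bis(benzyloxy)-6-hydroxybenzaldehyde
Conditions: BnBr (2.05 equiv), K2CO3, DMF, 0 °C to rt
Reagents that add atoms: benzyl bromide, BrCc1ccccc1
Why: Williamson O-benzylation in which the 4-OH and one ortho OH react, while the last ortho OH is held in the hydrogen bond to the aldehyde and survives two equivalents of bromide.

Step 2
Reactants: 2 2,4-bis(benzyloxy)-6-hydroxybenzaldehyde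
Product: 3 3,5-bis(benzyloxy)-2-(dimethoxymethyl)phenol
Conditions: HC(OMe)3, MeOH, PPTS (cat.), rt; Et3N quench, concentrate, use crude
Reagents that add atoms: trimethyl orthoformate, COC(OC)OC; methanol, CO (solvent, exchanges with the orthoformate)
Why: Acid-catalysed acetalisation driven by the orthoformate as water scavenger, with a basic quench and no chromatography because this electron-rich ortho-hydroxy acetal ionises on silica.

Step 3
Reactants: 4 2,4-dihydroxybenzaldehyde
Product: 5 2,4-bis(triisopropylsilyloxy)benzaldehyde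
Conditions: TIPSOTf (2.3 equiv), 2,6-lutidine, CH2Cl2, 0 °C to rt
Reagents that add atoms: triisopropylsilyl triflate, CC(C)[Si](C(C)C)(C(C)C)OS(=O)(=O)C(F)(F)F
Why: O-Silylation with the triflate, which is reactive enough to reach the hydrogen-bonded 2-OH as well as the 4-OH.

Step 4
Reactants: 5 2,4-bis(triisopropylsilyloxy)benzaldehyde
Product: 6 2,4-bis(triisopropylsilyloxy)styrene
Conditions: Ph3PCH3Br, KHMDS, THF, 0 °C to rt
Reagents that add atoms: methyltriphenylphosphonium bromide, C[P+](c1ccccc1)(c1ccccc1)c1ccccc1.[Br-]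
Why: Wittig methylenation of a non-enolisable aldehyde, which aryl TIPS ethers tolerate.

Step 5
Reactants: 3 3,5-bis(benzyloxy)-2-(dimethoxymethyl)phenol; 6 2,4-bis(triisopropylsilyloxy)styrene
Product: 8 (2S,4S)-5,7-bis(benzyloxy)-4-methoxy-2-[2,4-bis(triisopropylsilyloxy)phenyl]chroman (2,4-cis), via 4-methoxy-ortho-quinone methide 7 (not isolated)
Conditions: TRIP N-triflylphosphoramide (5 mol%, its enantiomer chosen for the 2S,4S product), 5 Å MS, toluene, −40 °C; 6 (1.5 equiv) added over 6 h; chromatography on Et3N-treated silica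
Reagents that add atoms: none
Why: Proposed new method: the acid ionises acetal 3 with loss of methanol to the ortho-hydroxyaryl oxocarbenium ion (the protonated form of methoxy-ortho-quinone methide 7), held as a contact ion pair whose phenol OH is hydrogen-bonded to the chiral phosphoramide anion; the terminal CH2 of styrene 6 attacks C4 and the phenol oxygen then captures the 2,4-bis(silyloxy)benzyl cation, an asynchronous inverse-electron-demand oxa-[4+2]. The closest known reactions are the chiral phosphoric acid and N-triflylphosphoramide catalysed [4+2] cycloadditions of ortho-quinone methides with styrenes and the achiral acid-mediated salicylaldehyde acetal–styrene annulation that gives racemic cis-4-alkoxyflavans. Ring C closes as a six-membered oxacycle in the [4+2] mode, C3–C4 first and O1–C2 second by 6-exo capture of the benzylic cation. C4 is set by the chiral anion, which shields one face of the oxocarbenium carbon during C–C bond formation; C2 is set by the substrate, since closure through the endo, chair-like arrangement places the B-ring aryl pseudo-equatorial and cis to the methoxy group, relaying 4S to 2S. The step needs cross-addition to win over cationic oligomerisation of 6 and over Friedel–Crafts attack of the electron-rich A ring on the cation; the unhindered, strongly nucleophilic CH2 terminus of the dioxygenated styrene, its slow addition at low temperature and removal of methanol by the sieves should secure this, and any trans isomer is removed here because it would carry the opposite C2 configuration into the flavanone.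

Step 6
Reactants: 8 (2S,4S)-5,7-bis(benzyloxy)-4-methoxy-2-[2,4-bis(triisopropylsilyloxy)phenyl]chroman
Product: 10 (2S)-5,7-bis(benzyloxy)-2-[2,4-bis(triisopropylsilyloxy)phenyl]chroman-4-one, via C4 hemiketal 9 (not isolated)
Conditions: DDQ (1.3 equiv), CH2Cl2/pH 7 buffer (10:1), 0 °C to rt
Reagents that add atoms: water, O
Why: DDQ benzylic ether oxidation, in which hydride abstraction from the C4–H flanked by OMe and the trioxygenated ring A gives an oxocarbenium ion, water adds to give hemiketal 9, and loss of methanol leaves the ketone, so the C4 stereocentre is removed and C2 is untouched.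

Step 7
Reactants: 10 (2S)-5,7-bis(benzyloxy)-2-[2,4-bis(triisopropylsilyloxy)phenyl]chroman-4-one
Product: 11 (2S)-5,7-dihydroxy-2-[2,4-bis(triisopropylsilyloxy)phenyl]chroman-4-one
Conditions: H2 (1 atm), 10% Pd/C, EtOAc, rt
Reagents that add atoms: none
Why: Hydrogenolysis of the two benzyl ethers under neutral conditions in a non-protic solvent, which should leave the aryl TIPS ethers, the aryl ketone and the C2–O1 bond intact.

Step 8
Reactants: 11 (2S)-5,7-dihydroxy-2-[2,4-bis(triisopropylsilyloxy)phenyl]chroman-4-one; 12 3-chloro-3-methylbut-1-yne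
Product: 13 (2S)-5-hydroxy-7-[(2-methylbut-3-yn-2-yl)oxy]-2-[2,4-bis(triisopropylsilyloxy)phenyl]chroman-4-one
Conditions: CuCl2·2H2O (1 mol%), DBU (1.2 equiv), MeCN–THF, 0 °C
Reagents that add atoms: none
Why: Copper-catalysed propargylic etherification of the more acidic 7-OH, with the 5-OH held in the hydrogen bond to C4=O and the 7-phenoxide lowering the acidity of C3–H so that ring opening and epimerisation at C2 are disfavoured.

Step 9
Reactants: 13 (2S)-5-hydroxy-7-[(2-methylbut-3-yn-2-yl)oxy]-2-[2,4-bis(triisopropylsilyloxy)phenyl]chroman-4-one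
Product: 14 (2S)-5-hydroxy-7-[(2-methylbut-3-en-2-yl)oxy]-2-[2,4-bis(triisopropylsilyloxy)phenyl]chroman-4-one
Conditions: H2 (1 atm), Lindlar catalyst, quinoline, EtOAc, rt, stopped at 1 equiv H2
Reagents that add atoms: none
Why: Lindlar semihydrogenation of the terminal alkyne to the 1,1-dimethylallyl ether.

Step 10
Reactants: 14 (2S)-5-hydroxy-7-[(2-methylbut-3-en-2-yl)oxy]-2-[2,4-bis(triisopropylsilyloxy)phenyl]chroman-4-one
Product: 15 (2S)-5-hydroxy-6-iodo-7-[(2-methylbut-3-en-2-yl)oxy]-2-[2,4-bis(triisopropylsilyloxy)phenyl]chroman-4-one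
Conditions: NIS (1.05 equiv), DMF, 0 °C, dark
Reagents that add atoms: N-iodosuccinimide, O=C1CCC(=O)N1I
Why: Electrophilic aromatic iodination ortho to the free chelated 5-OH, the C6 preference known for 5-hydroxy-7-alkoxyflavones, under neutral conditions that should spare the tertiary allyl ether and the less activated bis-silylated ring B.

Step 11
Reactants: 15 (2S)-5-hydroxy-6-iodo-7-[(2-methylbut-3-en-2-yl)oxy]-2-[2,4-bis(triisopropylsilyloxy)phenyl]chroman-4-one
Product: 17 (2S)-5,7-dihydroxy-6-iodo-8-(3-methylbut-2-en-1-yl)-2-[2,4-bis(triisopropylsilyloxy)phenyl]chroman-4-one, via C8 dienone 16 (not isolated)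
Conditions: toluene, 110 °C, sealed tube
Reagents that add atoms: none
Why: Aromatic Claisen rearrangement ([3,3]) of the 1,1-dimethylallyl ether, in which iodine blocks C6 so that the allyl unit is delivered with inversion to C8 as a prenyl group and dienone 16 tautomerises to the phenol.

Step 12
Reactants: 18 3-methylbut-1-yne
Product: 19 (E)-4,4,5,5-tetramethyl-2-(3-methylbut-1-en-1-yl)-1,3,2-dioxaborolane
Conditions: HBpin (1.1 equiv), Cp2Zr(H)Cl (5 mol%), Et3N (5 mol%), CH2Cl2, sealed vessel, rt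
Reagents that add atoms: pinacolborane, CC1(C)OBOC1(C)C
Why: Zirconium-catalysed syn, anti-Markovnikov hydroboration of the terminal alkyne gives the (E)-alkenylboronate.

Step 13
Reactants: 17 (2S)-5,7-dihydroxy-6-iodo-8-(3-methylbut-2-en-1-yl)-2-[2,4-bis(triisopropylsilyloxy)phenyl]chroman-4-one; 19 (E)-4,4,5,5-tetramethyl-2-(3-methylbut-1-en-1-yl)-1,3,2-dioxaborolane
Product: 20 (2S)-5,7-dihydroxy-6-[(E)-3-methylbut-1-en-1-yl]-8-(3-methylbut-2-en-1-yl)-2-[2,4-bis(triisopropylsilyloxy)phenyl]chroman-4-one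
Conditions: SPhos Pd G3 (5 mol%), K3PO4 (3 equiv), THF/H2O (10:1), degassed, 45 °C
Reagents that add atoms: none
Why: Suzuki–Miyaura coupling with retention of the (E)-geometry, placed after the Claisen step so that the aryl–palladium intermediate never has an ortho propargyl or allyl ether to cyclise onto, while the 7-phenoxide formed under the phosphate base protects C3–H from deprotonation.

Step 14
Reactants: 20 (2S)-5,7-dihydroxy-6-[(E)-3-methylbut-1-en-1-yl]-8-(3-methylbut-2-en-1-yl)-2-[2,4-bis(triisopropylsilyloxy)phenyl]chroman-4-one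
Product: 21 (2S)-2-(2,4-dihydroxyphenyl)-5,7-dihydroxy-6-[(E)-3-methylbut-1-en-1-yl]-8-(3-methylbut-2-en-1-yl)chroman-4-one (CNP0290067.1)
Conditions: TBAF/AcOH (1:1, 2.5 equiv), THF, 0 °C to rt
Reagents that add atoms: none
Why: Fluoride desilylation buffered with acetic acid, so that no B-ring phenoxide forms that could open ring C through a quinone methide and racemise C2.

**Compound list**
1 | 2,4,6-trihydroxybenzaldehyde | O=Cc1c(O)cc(O)cc1O | starting material
2 | 2,4-bis(benzyloxy)-6-hydroxybenzaldehyde | O=Cc1c(O)cc(OCc2ccccc2)cc1OCc1ccccc1 | intermediate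
3 | 3,5-bis(benzyloxy)-2-(dimethoxymethyl)phenol | COC(OC)c1c(O)cc(OCc2ccccc2)cc1OCc1ccccc1 | intermediate
4 | 2,4-dihydroxybenzaldehyde | O=Cc1ccc(O)cc1O | starting material
5 | 2,4-bis(triisopropylsilyloxy)benzaldehyde | O=Cc1ccc(O[Si](C(C)C)(C(C)C)C(C)C)cc1O[Si](C(C)C)(C(C)C)C(C)C | intermediate
6 | 2,4-bis(triisopropylsilyloxy)styrene | C=Cc1ccc(O[Si](C(C)C)(C(C)C)C(C)C)cc1O[Si](C(C)C)(C(C)C)C(C)C | intermediate
7 | 3,5-bis(benzyloxy)-6-(methoxymethylidene)cyclohexa-2,4-dien-1-one (methoxy-ortho-quinone methide, formed in situ as its protonated ion pair) | COC=C1C(=O)C=C(OCc2ccccc2)C=C1OCc3ccccc3 | intermediate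
8 | (2S,4S)-5,7-bis(benzyloxy)-4-methoxy-2-[2,4-bis(triisopropylsilyloxy)phenyl]chroman (2,4-cis) | c1c(OCc3ccccc3)cc(OCc3ccccc3)c2c1O[C@H](c1ccc(O[Si](C(C)C)(C(C)C)C(C)C)cc1O[Si](C(C)C)(C(C)C)C(C)C)C[C@@H]2OC | intermediate
9 | (2S)-5,7-bis(benzyloxy)-4-hydroxy-4-methoxy-2-[2,4-bis(triisopropylsilyloxy)phenyl]chroman (C4 hemiketal, formed in situ, C4 epimers) | c1c(OCc3ccccc3)cc(OCc3ccccc3)c2c1O[C@H](c1ccc(O[Si](C(C)C)(C(C)C)C(C)C)cc1O[Si](C(C)C)(C(C)C)C(C)C)CC2(O)OC | intermediate
10 | (2S)-5,7-bis(benzyloxy)-2-[2,4-bis(triisopropylsilyloxy)phenyl]chroman-4-one | c1c(OCc3ccccc3)cc(OCc3ccccc3)c2c1O[C@H](c1ccc(O[Si](C(C)C)(C(C)C)C(C)C)cc1O[Si](C(C)C)(C(C)C)C(C)C)CC2=O | intermediate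
11 | (2S)-5,7-dihydroxy-2-[2,4-bis(triisopropylsilyloxy)phenyl]chroman-4-one | c1c(O)cc(O)c2c1O[C@H](c1ccc(O[Si](C(C)C)(C(C)C)C(C)C)cc1O[Si](C(C)C)(C(C)C)C(C)C)CC2=O | intermediate
12 | 3-chloro-3-methylbut-1-yne | CC(C)(Cl)C#C | starting material
13 | (2S)-5-hydroxy-7-[(2-methylbut-3-yn-2-yl)oxy]-2-[2,4-bis(triisopropylsilyloxy)phenyl]chroman-4-one | c1c(OC(C)(C)C#C)cc(O)c2c1O[C@H](c1ccc(O[Si](C(C)C)(C(C)C)C(C)C)cc1O[Si](C(C)C)(C(C)C)C(C)C)CC2=O | intermediate
14 | (2S)-5-hydroxy-7-[(2-methylbut-3-en-2-yl)oxy]-2-[2,4-bis(triisopropylsilyloxy)phenyl]chroman-4-one | c1c(OC(C)(C)C=C)cc(O)c2c1O[C@H](c1ccc(O[Si](C(C)C)(C(C)C)C(C)C)cc1O[Si](C(C)C)(C(C)C)C(C)C)CC2=O | intermediate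
15 | (2S)-5-hydroxy-6-iodo-7-[(2-methylbut-3-en-2-yl)oxy]-2-[2,4-bis(triisopropylsilyloxy)phenyl]chroman-4-one | c1c(OC(C)(C)C=C)c(I)c(O)c2c1O[C@H](c1ccc(O[Si](C(C)C)(C(C)C)C(C)C)cc1O[Si](C(C)C)(C(C)C)C(C)C)CC2=O | intermediate
16 | (2S)-5-hydroxy-6-iodo-8-(3-methylbut-2-en-1-yl)-2-[2,4-bis(triisopropylsilyloxy)phenyl]-2,3-dihydro-8H-chromene-4,7-dione (C8 dienone, formed in situ, C8 epimers) | CC(C)=CCC1C(=O)C(I)=C(O)C2=C1O[C@H](c1ccc(O[Si](C(C)C)(C(C)C)C(C)C)cc1O[Si](C(C)C)(C(C)C)C(C)C)CC2=O | intermediate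
17 | (2S)-5,7-dihydroxy-6-iodo-8-(3-methylbut-2-en-1-yl)-2-[2,4-bis(triisopropylsilyloxy)phenyl]chroman-4-one | CC(C)=CCc1c(O)c(I)c(O)c2c1O[C@H](c1ccc(O[Si](C(C)C)(C(C)C)C(C)C)cc1O[Si](C(C)C)(C(C)C)C(C)C)CC2=O | intermediate
18 | 3-methylbut-1-yne | CC(C)C#C | starting material
19 | (E)-4,4,5,5-tetramethyl-2-(3-methylbut-1-en-1-yl)-1,3,2-dioxaborolane | CC(C)/C=C/B1OC(C)(C)C(C)(C)O1 | intermediate
20 | (2S)-5,7-dihydroxy-6-[(E)-3-methylbut-1-en-1-yl]-8-(3-methylbut-2-en-1-yl)-2-[2,4-bis(triisopropylsilyloxy)phenyl]chroman-4-one | CC(C)=CCc1c(O)c(/C=C/C(C)C)c(O)c2c1O[C@H](c1ccc(O[Si](C(C)C)(C(C)C)C(C)C)cc1O[Si](C(C)C)(C(C)C)C(C)C)CC2=O | intermediate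
21 | (2S)-2-(2,4-dihydroxyphenyl)-5,7-dihydroxy-6-[(E)-3-methylbut-1-en-1-yl]-8-(3-methylbut-2-en-1-yl)chroman-4-one | CC(C)=CCc1c(O)c(/C=C/C(C)C)c(O)c2c1O[C@H](c1ccc(O)cc1O)CC2=O | target

**Step count**
Total steps: 14. Longest linear sequence: 11 (steps 1, 2, 5, 6, 7, 8, 9, 10, 11, 13, 14).

**Steps most likely to fail**

1. Step 5 (Proposed new method). The chiral anion may discriminate the faces of the oxocarbenium carbon poorly, and the cis relay from C4 to C2 may be incomplete. The styrene may oligomerise cationically, the electron-rich A ring may attack the cation in a Friedel–Crafts self-condensation, and the product may re-ionise at C4. The fallback uses known chemistry, sets out from 3 and 6 and returns at 8. An achiral acid (diphenyl phosphate, 10 mol%, CH2Cl2, 0 °C) effects the known acetal–styrene annulation to the racemic cis-4-methoxyflavan, that is 8 together with its mirror image (2R,4R)-5,7-bis(benzyloxy)-4-methoxy-2-[2,4-bis(triisopropylsilyloxy)phenyl]chroman F1. Preparative HPLC on a polysaccharide chiral phase separates 8, which re-enters at step 6. This answers loss of enantiocontrol; it does not help if the annulation itself fails on this substrate.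

2. Step 10. Iodination may not discriminate C6 from C8, or may touch ring B or the terminal alkene; a wrong or mixed regiochemistry would misdirect the Claisen step. The fallback sets out from 11 and returns at 21, fixing the regiochemistry by a sigmatropic relay from O5 instead of by electrophilic selectivity. Selective silylation of the non-chelated 7-OH (TIPSCl, imidazole, DMF) gives (2S)-5-hydroxy-7-(triisopropylsilyloxy)-2-[2,4-bis(triisopropylsilyloxy)phenyl]chroman-4-one F2. Mitsunobu etherification of the 5-OH with prenol (PPh3, DIAD, THF) gives the 5-O-prenyl ether F3. A europium(III)-catalysed Claisen–Cope sequence (Eu(fod)3, CHCl3, 60 °C), the known O5→C6→C8 relay of 5-O-prenylflavanones, gives the 5-hydroxy-8-prenyl compound F4. Its only free A-ring position is C6, so NIS gives the 6-iodide F5 without a regiochemical choice. Suzuki coupling with 19 as in step 13 gives the 6-alkenyl tris-silyl ether F6, and TBAF/AcOH removes the three silyl groups to give 21.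

3. Step 13. Oxidative addition may be slow at the doubly ortho-oxygenated, phenoxide-rich iodide, protodeiodination may compete, and the aqueous base may erode C2 by reversible ring opening. The fallback sets out from 18 and 17 and returns at 20, replacing the base-mediated boron coupling with a base-free tin coupling. Palladium-catalysed syn-hydrostannylation of 18 (Bu3SnH, Pd(PPh3)2Cl2 cat., THF, sealed) gives (E)-tributyl(3-methylbut-1-en-1-yl)stannane F7 after removal of the minor internal isomer. Stille coupling of F7 with 17 (Pd2(dba)3, AsPh3, CuI, DMF, 50 °C) under neutral conditions gives 20, which goes on to step 14.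

**Further compounds**
F1 | step 5 | (2R,4R)-5,7-bis(benzyloxy)-4-methoxy-2-[2,4-bis(triisopropylsilyloxy)phenyl]chroman (mirror image of 8) | c1c(OCc3ccccc3)cc(OCc3ccccc3)c2c1O[C@@H](c1ccc(O[Si](C(C)C)(C(C)C)C(C)C)cc1O[Si](C(C)C)(C(C)C)C(C)C)C[C@H]2OC
F2 | step 10 | (2S)-5-hydroxy-7-(triisopropylsilyloxy)-2-[2,4-bis(triisopropylsilyloxy)phenyl]chroman-4-one | c1c(O[Si](C(C)C)(C(C)C)C(C)C)cc(O)c2c1O[C@H](c1ccc(O[Si](C(C)C)(C(C)C)C(C)C)cc1O[Si](C(C)C)(C(C)C)C(C)C)CC2=O
F3 | step 10 | (2S)-5-[(3-methylbut-2-en-1-yl)oxy]-7-(triisopropylsilyloxy)-2-[2,4-bis(triisopropylsilyloxy)phenyl]chroman-4-one | c1c(O[Si](C(C)C)(C(C)C)C(C)C)cc(OCC=C(C)C)c2c1O[C@H](c1ccc(O[Si](C(C)C)(C(C)C)C(C)C)cc1O[Si](C(C)C)(C(C)C)C(C)C)CC2=O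
F4 | step 10 | (2S)-5-hydroxy-8-(3-methylbut-2-en-1-yl)-7-(triisopropylsilyloxy)-2-[2,4-bis(triisopropylsilyloxy)phenyl]chroman-4-one | CC(C)=CCc1c(O[Si](C(C)C)(C(C)C)C(C)C)cc(O)c2c1O[C@H](c1ccc(O[Si](C(C)C)(C(C)C)C(C)C)cc1O[Si](C(C)C)(C(C)C)C(C)C)CC2=O
F5 | step 10 | (2S)-5-hydroxy-6-iodo-8-(3-methylbut-2-en-1-yl)-7-(triisopropylsilyloxy)-2-[2,4-bis(triisopropylsilyloxy)phenyl]chroman-4-one | CC(C)=CCc1c(O[Si](C(C)C)(C(C)C)C(C)C)c(I)c(O)c2c1O[C@H](c1ccc(O[Si](C(C)C)(C(C)C)C(C)C)cc1O[Si](C(C)C)(C(C)C)C(C)C)CC2=O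
F6 | step 10 | (2S)-5-hydroxy-6-[(E)-3-methylbut-1-en-1-yl]-8-(3-methylbut-2-en-1-yl)-7-(triisopropylsilyloxy)-2-[2,4-bis(triisopropylsilyloxy)phenyl]chroman-4-one | CC(C)=CCc1c(O[Si](C(C)C)(C(C)C)C(C)C)c(/C=C/C(C)C)c(O)c2c1O[C@H](c1ccc(O[Si](C(C)C)(C(C)C)C(C)C)cc1O[Si](C(C)C)(C(C)C)C(C)C)CC2=O
F7 | step 13 | (E)-tributyl(3-methylbut-1-en-1-yl)stannane | CCCC[Sn](CCCC)(CCCC)/C=C/C(C)C
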